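**Assumption:** the target SMILES contains no stereocentre (both ring C=C bonds are cis by ring constraint), so the target is achiral and no enantiocontrol is needed. The only geometry set on the way is the (2E)-alkene of dienone 13/14, which is consumed in the key step.

## Retrosynthetic overview

1. The target ⇐ its bis-MOM ether 15 (phenol unveiling last).
2. 15 ⇐ o-bromo diaryl ether dienone 14: one Pd-catalysed step forms the aryl–C bond, the oxepine ring and the 2H-pyran ring together.
3. 14 ⇐ bromophenol 6 (prenylated ring) + o-fluoroaryl dienone 13 (other ring), joined by SNAr.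
4. 6 ⇐ resorcinol (mono-MOM, ortho-Br, para-I, selective I→prenyl); 13 ⇐ 3-fluorophenol (MOM, para-Br, Mg exchange/acetylation, aldol condensation with prenal).
5. Ring order: both benzene rings are bought; diaryl ether first; oxepine and pyran close simultaneously.

## Route

### Fragment A (prenylated ring)

**Step 1**
Reactants: 1, resorcinol
Product: 2, 3-(methoxymethoxy)phenol
Conditions: 1 (3 equiv), MOMCl (1 equiv), i-Pr2NEt, CH2Cl2/THF, 0 °C to rt; excess 1 removed by water wash
Reagents that add atoms: chloromethyl methyl ether (MOMCl), COCCl
Why: Williamson-type mono-protection of a symmetric diol; excess resorcinol suppresses the bis-ether and no regiochemical question arises.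

**Step 2**
Reactants: 2, 3-(methoxymethoxy)phenol
Product: 3, 2-bromo-5-(methoxymethoxy)phenol
Conditions: NBS (1.0 equiv), i-Pr2NH (10 mol %), CH2Cl2, -20 to 0 °C
Reagents that add atoms: N-bromosuccinimide, O=C1CCC(=O)N1Br
Why: Amine-mediated ortho-selective electrophilic bromination of a phenol; of the two ortho sites, the one para to OMOM is more activated and far less hindered than the one between the two oxygens.

**Step 3**
Reactants: 3, 2-bromo-5-(methoxymethoxy)phenol
Product: 4, 2-bromo-4-iodo-5-(methoxymethoxy)phenol
Conditions: NIS (1.05 equiv), MeCN, 0 °C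
Reagents that add atoms: N-iodosuccinimide, O=C1CCC(=O)N1I
Why: Electrophilic aromatic iodination; the only remaining activated and accessible position is para to the free OH (ortho to OMOM), since the site between the oxygens is sterically blocked.

**Step 4**
Reactants: 4, 2-bromo-4-iodo-5-(methoxymethoxy)phenol; 5, prenyl bromide (1-bromo-3-methylbut-2-ene)
Product: 6, 2-bromo-5-(methoxymethoxy)-4-(3-methylbut-2-en-1-yl)phenol
Conditions: MeMgCl (1.0 equiv), THF, -40 °C; i-PrMgCl·LiCl (1.1 equiv), -40 to -15 °C; Li2CuCl4 (5 mol %), 5 (1.3 equiv), -40 °C to rt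
Reagents that add atoms: none besides reactant 5 (CC(C)=CCBr)
Why: Chemoselective iodine–magnesium exchange on the magnesium phenoxide (C–I much faster than C–Br, helped by ortho-OMOM chelation), then Cu-catalysed SN2 allylation (Kochi type) gives the linear prenyl arene and keeps the C–Br bond for Step 10.

### Fragment B (non-prenylated ring plus C5 unit)

**Step 5**
Reactants: 7, 3-fluorophenol
Product: 8, 1-fluoro-3-(methoxymethoxy)benzene
Conditions: MOMCl, i-Pr2NEt, CH2Cl2, 0 °C to rt
Reagents that add atoms: chloromethyl methyl ether, COCCl
Why: Standard Williamson-type MOM protection of a phenol.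

**Step 6**
Reactants: 8, 1-fluoro-3-(methoxymethoxy)benzene
Product: 9, 1-bromo-2-fluoro-4-(methoxymethoxy)benzene
Conditions: NBS (1.05 equiv), MeCN, 0 °C to rt
Reagents that add atoms: N-bromosuccinimide, O=C1CCC(=O)N1Br
Why: Para-selective electrophilic bromination of an aryl ether with NBS/MeCN; the stronger donor (OMOM) directs para to itself, which is ortho to F.

**Step 7**
Reactants: 9, 1-bromo-2-fluoro-4-(methoxymethoxy)benzene; 10, N-methoxy-N-methylacetamide
Product: 11, 1-[2-fluoro-4-(methoxymethoxy)phenyl]ethan-1-one
Conditions: i-PrMgCl·LiCl (1.1 equiv), THF, 0 °C to rt; then 10, -20 °C to rt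
Reagents that add atoms: none besides reactant 10 (CC(=O)N(C)OC)
Why: Bromine–magnesium exchange (accelerated by ortho-F; the Grignard does not eliminate to a benzyne at this temperature) followed by Weinreb ketone synthesis, whose chelated adduct prevents over-addition.

**Step 8**
Reactants: 11, 1-[2-fluoro-4-(methoxymethoxy)phenyl]ethan-1-one; 12, 3-methylbut-2-enal (prenal)
Product: 13, (2E)-1-[2-fluoro-4-(methoxymethoxy)phenyl]-5-methylhexa-2,4-dien-1-one
Conditions: LiHMDS, THF, -78 °C; 12; then MsCl, Et3N, -78 °C to rt
Reagents that add atoms: none besides reactant 12 (CC(C)=CC=O)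
Why: Directed aldol 1,2-addition of the pre-formed lithium enolate to the enal, then mesylation/E1cB elimination (stepwise Claisen–Schmidt condensation, avoiding prenal self-condensation) gives the thermodynamically favoured (E)-dienone.

### Union and end game

**Step 9**
Reactants: 6, 2-bromo-5-(methoxymethoxy)-4-(3-methylbut-2-en-1-yl)phenol; 13, the (2E)-fluoroaryl dienone
Product: 14, (2E)-1-{2-[2-bromo-5-(methoxymethoxy)-4-(3-methylbut-2-en-1-yl)phenoxy]-4-(methoxymethoxy)phenyl}-5-methylhexa-2,4-dien-1-one
Conditions: 6 (1.1 equiv), KHMDS (1.0 equiv vs 6), THF, 0 °C; swap to DMSO, add 13, 18-crown-6 (10 mol %), 80 °C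
Reagents that add atoms: none
Why: SNAr of the ortho-acyl-activated fluoride by a pre-formed phenoxide (no excess base); phenoxide oxa-Michael addition to the dienone is reversible while fluoride loss is not, and the aryl bromide is inert.

**Step 10 (key step)**
Reactants: 14, the o-bromo diaryl ether dienone
Product: 15, bis(methoxymethyl) ether of the target. This is a dibenzo[b,f]oxepine whose C10=C11 bond is shared with a 2,2-dimethyl-2H-pyran. The pyran O sits on the carbon bonded to the non-prenylated ring, and the pyran CH=CH on the carbon bonded to the prenylated ring. One OMOM is para to the pyran-O-bearing carbon on the non-prenylated ring; the other OMOM is on the prenylated ring, ortho to the prenyl group.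
Conditions: Pd2(dba)3 (2.5 mol %), P(t-Bu)3·HBF4 (10 mol %), K3PO4 (3 equiv), 1,4-dioxane (0.02 M), 90 °C, carboxylate-free
Reagents that add atoms: none
Why: Proposed new method: an interrupted intramolecular Heck reaction of a 1-aryl-2,4-dienone. Oxidative addition into C–Br is followed by 7-exo arylpalladation of the diene at its acyl-bearing terminus; both the exo mode (as in oxindole-forming Heck cyclisations) and formation of an η3-allyl-Pd over the next three carbons direct the aryl group there. The intermediate then closes the pyran either by base-mediated enolisation and attack of the enolate oxygen on the CMe2 terminus of the π-allyl, or by syn β-hydride elimination to the (Z)-1-oxatriene (acyl cis to vinyl, fixed by syn-insertion/syn-elimination) and spontaneous oxa-6π electrocyclisation. Both paths give the same 2H-pyran and regenerate Pd(0); the closest known reactions are the Mizoroki–Heck cyclisation and Larock carbo-oxygenation (heteroannulation) of 1,3-dienes.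

**Step 11**
Reactants: 15, bis(methoxymethyl) ether of the target
Product: 16, target
Conditions: TMSOTf (4 equiv), 2,2'-bipyridyl (6 equiv), CH2Cl2, 0 °C to rt; then H2O, rt
Reagents that add atoms: none
Why: Fujioka-type non-protic cleavage of aryl MOM ethers via the aryl TMS ethers, which hydrolyse on aqueous work-up; the buffered conditions should spare the o-prenylphenol (no chroman formation) and the dienol ether of the pyran.

## Compound list

1 | resorcinol | Oc1cccc(O)c1 | starting material
2 | 3-(methoxymethoxy)phenol | COCOc1cccc(O)c1 | intermediate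
3 | 2-bromo-5-(methoxymethoxy)phenol | COCOc1ccc(Br)c(O)c1 | intermediate
4 | 2-bromo-4-iodo-5-(methoxymethoxy)phenol | COCOc1cc(O)c(Br)cc1I | intermediate
5 | prenyl bromide (1-bromo-3-methylbut-2-ene) | CC(C)=CCBr | starting material
6 | 2-bromo-5-(methoxymethoxy)-4-(3-methylbut-2-en-1-yl)phenol | COCOc1cc(O)c(Br)cc1CC=C(C)C | intermediate
7 | 3-fluorophenol | Oc1cccc(F)c1 | starting material
8 | 1-fluoro-3-(methoxymethoxy)benzene | COCOc1cccc(F)c1 | intermediate
9 | 1-bromo-2-fluoro-4-(methoxymethoxy)benzene | COCOc1ccc(Br)c(F)c1 | intermediate
10 | N-methoxy-N-methylacetamide | CC(=O)N(C)OC | starting material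
11 | 1-[2-fluoro-4-(methoxymethoxy)phenyl]ethan-1-one | CC(=O)c1ccc(OCOC)cc1F | intermediate
12 | 3-methylbut-2-enal (prenal) | CC(C)=CC=O | starting material
13 | (2E)-1-[2-fluoro-4-(methoxymethoxy)phenyl]-5-methylhexa-2,4-dien-1-one | CC(C)=C/C=C/C(=O)c1ccc(OCOC)cc1F | intermediate
14 | (2E)-1-{2-[2-bromo-5-(methoxymethoxy)-4-(3-methylbut-2-en-1-yl)phenoxy]-4-(methoxymethoxy)phenyl}-5-methylhexa-2,4-dien-1-one | CC(C)=C/C=C/C(=O)c1ccc(OCOC)cc1Oc1cc(OCOC)c(CC=C(C)C)cc1Br | intermediate
15 | bis(methoxymethyl) ether of the target | CC(C)=CCc1cc2c(cc1OCOC)Oc1cc(OCOC)ccc1C1=C2C=CC(C)(C)O1 | intermediate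
16 | target | CC(C)=CCc1cc2c(cc1O)Oc1cc(O)ccc1C1=C2C=CC(C)(C)O1 | target

## Summary

Total steps: 11.
Longest linear sequence: 7 (Steps 1–4, 9–11; equally Steps 5–8, 9–11).

Three steps most likely to fail:

1. **Step 10 (proposed new Pd cascade).** Risks are 8-endo insertion, Pd C–H arylation to a dibenzofuran, or a non-cyclising (E)-alkylidene ketone. Fallback (known chemistry): couple 6 with acetophenone 11 by SNAr, close the oxepine by standard Pd-catalysed intramolecular ketone α-arylation (Pd2(dba)3/XPhos, K3PO4 or NaOt-Bu, toluene, 90 °C) to the dibenzo[b,f]oxepin-10(11H)-one, then LDA/prenal aldol and MsCl/Et3N dehydration; the resulting 1-oxatriene undergoes oxa-6π electrocyclisation to 15.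

2. **Step 9 (SNAr on a base-sensitive dienone).** Risk is deconjugation or oligomerisation of 13 at the temperature needed for fluoride displacement. Fallback: reverse the order of bond construction. Make the diaryl ether from 6 and acetophenone 11 (K2CO3, DMF, 120 °C, no diene present), then install the dienone on the diaryl ether by the Step 8 aldol condensation with 12 to reach 14.

3. **Step 11 (MOM removal from an acid-sensitive product).** Risk is chroman formation from the o-prenylphenol or opening of the pyran dienol ether. Fallback: change the protecting-group plan. Cleave both MOM ethers at the stage of dienone 14 (before the pyran exists), re-protect as the bis-TBS ether, run Step 10, and finish with TBAF/AcOH so the last step is fluoride-mediated.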